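**Plan**

1. Retrosynthesis: the three phenolic MOM ethers come off last; before that, the bond between the benzophenone carbonyl carbon and the ring-A carbon lying between the OH- and OMe-bearing carbons is cut.
2. Enabling feature: on ring B the ketone carbon and the formyl carbon sit on neighbouring ring atoms, so together they are the open form of a 3-methoxyphthalide (lactone C1 = ketone carbon, acetal C3 = formyl carbon). The ring-A carbon is flanked by two oxygen-bearing carbons and is the site of directed ortho-lithiation.
3. Ring B: methyl 3,5-dihydroxybenzoate is formylated, MOM-protected, closed to the temporary lactone ring (hydrolysis, pseudo-esterification), brominated at C7 and prenylated by Stille coupling.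
4. Ring A: 2-chloro-3-methylphenol is MOM-protected, borylated/oxidised at its only unflanked C–H and O-methylated, which fixes the Cl/OH/OMe pattern without electrophilic chlorination.
5. Union: the ring-A aryllithium adds once to the lactone carbonyl, the lactolate opens on work-up to ketone plus aldehyde, and acid then frees the three phenols.
6. Stereochemistry: the target has no stereocentre; the acetal carbon C3 of the phthalide intermediates is racemic and is erased in the key step.

Key step: step 10

Remark: the target SMILES has no stereocentre and no stereo double bond, so the achiral compound itself is the required single stereoisomer; lactol and pseudo-ester intermediates are used as racemates.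

**Route**

Step 1
Reactants: 1 methyl 3,5-dihydroxybenzoate
Product: 2 methyl 2-formyl-3,5-dihydroxybenzoate
Conditions: POCl3, DMF, MeCN, 0 °C→rt; then H2O, 50 °C
Reagents that add atoms: N,N-dimethylformamide CN(C)C=O; water O
Why: Vilsmeier–Haack formylation of a resorcinol should attack the position ortho to one hydroxyl and para to the other (C2 = C6 by symmetry) in preference to the position between the two hydroxyls, and hydrolysis of the iminium salt gives the aldehyde.

Step 2
Reactants: 2 methyl 2-formyl-3,5-dihydroxybenzoate
Product: 3 methyl 2-formyl-3,5-bis(methoxymethoxy)benzoate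
Conditions: MOMCl, i-Pr2NEt, CH2Cl2, 0 °C→rt
Reagents that add atoms: chloromethyl methyl ether COCCl
Why: Base-mediated O-alkylation (Williamson-type) of both phenols, with excess reagent to overcome the hydrogen bond of the 3-OH to the formyl group.

Step 3
Reactants: 3 methyl 2-formyl-3,5-bis(methoxymethoxy)benzoate
Product: 4 3-hydroxy-4,6-bis(methoxymethoxy)-2-benzofuran-1(3H)-one (racemic lactol)
Conditions: LiOH·H2O, THF–H2O, 0 °C→rt; then 1 M HCl to pH 3–4, 0 °C
Reagents that add atoms: lithium hydroxide [Li+].[OH-]
Why: Saponification assisted by the neighbouring formyl group (hydroxide adds to CHO and the hemiacetal alkoxide attacks the ester), after which the 2-formylbenzoic acid should close to its ring tautomer, the 3-hydroxyphthalide.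

Step 4
Reactants: 4 3-hydroxy-4,6-bis(methoxymethoxy)-2-benzofuran-1(3H)-one
Product: 5 3-methoxy-4,6-bis(methoxymethoxy)-2-benzofuran-1(3H)-one (racemic pseudo-ester)
Conditions: MeOH, PPTS (cat.), 3 Å MS, 40 °C
Reagents that add atoms: methanol CO
Why: Pseudo-esterification (acid-catalysed acetalisation of the lactol of a phthalaldehydic acid) should give the cyclic 3-methoxy lactone and not the open methyl ester, at an acidity too weak to cleave aryl MOM ethers.

Step 5
Reactants: 5 3-methoxy-4,6-bis(methoxymethoxy)-2-benzofuran-1(3H)-one
Product: 6 7-bromo-3-methoxy-4,6-bis(methoxymethoxy)-2-benzofuran-1(3H)-one (racemic)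
Conditions: NBS, MeCN, 0 °C→rt, dark
Reagents that add atoms: N-bromosuccinimide O=C1CCC(=O)N1Br
Why: Electrophilic aromatic bromination should occur at C7 (para to the C4 oxygen, ortho to the C6 oxygen, as in 3,5-dialkoxybenzoates), because C5 lies between two alkoxy groups and is shielded by the C4 MOM group that the C3 acetal pushes towards it.

Step 6
Reactants: 6 7-bromo-3-methoxy-4,6-bis(methoxymethoxy)-2-benzofuran-1(3H)-one
Product: 7 3-methoxy-4,6-bis(methoxymethoxy)-7-(3-methylbut-2-en-1-yl)-2-benzofuran-1(3H)-one (racemic)
Conditions: tributyl(prenyl)stannane, Pd(PPh3)4 (cat.), DMF, 95 °C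
Reagents that add atoms: tributyl(3-methylbut-2-en-1-yl)stannane CCCC[Sn](CCCC)(CCCC)CC=C(C)C
Why: Stille cross-coupling, in which the η3-prenyl palladium intermediate should reductively eliminate at its unsubstituted terminus to give the linear prenyl arene, under neutral conditions that leave the lactone acetal and MOM ethers untouched.

Step 7
Reactants: 8 2-chloro-3-methylphenol
Product: 9 2-chloro-1-(methoxymethoxy)-3-methylbenzene
Conditions: MOMCl, i-Pr2NEt, CH2Cl2, 0 °C→rt
Reagents that add atoms: chloromethyl methyl ether COCCl
Why: Base-mediated O-alkylation (Williamson-type) installs the MOM group that later serves as directing group for lithiation and as the only protecting group of ring A.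

Step 8
Reactants: 9 2-chloro-1-(methoxymethoxy)-3-methylbenzene
Product: 11 4-chloro-3-(methoxymethoxy)-5-methylphenol, via arylboronate 10 (not isolated)
Conditions: [Ir(OMe)(cod)]2 (cat.), dtbpy (cat.), B2pin2, THF, 80 °C; then 30% H2O2, aq. NaOH, 0 °C→rt
Reagents that add atoms: hydrogen peroxide OO
Why: Sterically controlled iridium-catalysed C–H borylation of a 1,2,3-trisubstituted benzene occurs at C5, the only C–H without an ortho substituent, and boronate oxidation (1,2-aryl shift from boron to oxygen) then gives the phenol para to chlorine.

Step 9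
Reactants: 11 4-chloro-3-(methoxymethoxy)-5-methylphenol
Product: 12 2-chloro-5-methoxy-1-(methoxymethoxy)-3-methylbenzene
Conditions: MeI, K2CO3, acetone, reflux
Reagents that add atoms: iodomethane CI
Why: Williamson ether synthesis on the only free phenol places the methoxy group para to chlorine.

Step 10
Reactants: 12 2-chloro-5-methoxy-1-(methoxymethoxy)-3-methylbenzene; 7 3-methoxy-4,6-bis(methoxymethoxy)-7-(3-methylbut-2-en-1-yl)-2-benzofuran-1(3H)-one
Product: 15 2-[3-chloro-6-methoxy-2-(methoxymethoxy)-4-methylbenzoyl]-4,6-bis(methoxymethoxy)-3-(3-methylbut-2-en-1-yl)benzaldehyde, via aryllithium 13 (not isolated), via lithium lactolate 14 (not isolated)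
Conditions: n-BuLi, THF, 0 °C; then 7, THF, −78 °C; AcOH, −78 °C→rt, H2O
Reagents that add atoms: none
Why: Proposed new method: n-BuLi removes the one ring-A proton flanked by the OMOM- and OMe-bearing carbons (directed ortho-metalation), and the resulting aryllithium 13 adds to the lactone C1=O of pseudo-ester 7, which the five-membered ring holds coplanar with ring B and accessible beside the 7-prenyl group, to give the cyclic lithium lactolate 14 that should not collapse at −78 °C, so that neither ketone nor aldehyde is present while aryllithium remains. On quenching with acetic acid the hemiketal opens to the diaryl ketone and the C3 methyl hemiacetal loses methanol, so the aryl–carbonyl bond, the tetra-ortho-substituted ketone and the formyl group appear in one operation at their final oxidation levels. The closest known reaction types are the mono-addition of aryllithiums to phthalides (giving 1-aryl lactols or 2-(hydroxymethyl)benzophenones) and the addition of aryl Grignard reagents to pseudo-esters of 2-aroylbenzoic acids; new here is the use of a pseudo-ester of a formyl acid that still carries its C3–H as a 2-formylbenzoyl cation equivalent. No ring is closed (the temporary lactone ring is opened), and the two stereocentres of 14 (C1 and C3) are erased on ring opening, so no stereocontrol is required. The step needs site selectivity of lithiation (secured by the two flanking oxygen donors, with chlorine meta to lithium so that no aryne can form), chemoselectivity for C1=O over the C3 acetal carbon and the C3–H (no Lewis acid is present to ionise the C3–OMe bond, and carbonyl addition at −78 °C should outrun proton transfer) and single addition (secured by the stability of 14 and the cold acidic quench).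

Step 11
Reactants: 15 2-[3-chloro-6-methoxy-2-(methoxymethoxy)-4-methylbenzoyl]-4,6-bis(methoxymethoxy)-3-(3-methylbut-2-en-1-yl)benzaldehyde
Product: 16 Pestalone F
Conditions: 3 M aq. HCl, THF, 45 °C
Reagents that add atoms: none
Why: Acid-catalysed acetal hydrolysis of the three aryl MOM ethers (two of them activated by the ortho carbonyl groups) under dilute conditions that an aryl prenyl group is expected to survive.

**Compound list**

1 | methyl 3,5-dihydroxybenzoate | COC(=O)c1cc(O)cc(O)c1 | starting material
2 | methyl 2-formyl-3,5-dihydroxybenzoate | COC(=O)c1cc(O)cc(O)c1C=O | intermediate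
3 | methyl 2-formyl-3,5-bis(methoxymethoxy)benzoate | COC(=O)c1cc(OCOC)cc(OCOC)c1C=O | intermediate
4 | 3-hydroxy-4,6-bis(methoxymethoxy)-2-benzofuran-1(3H)-one (racemic) | O=C1OC(O)c2c(OCOC)cc(OCOC)cc21 | intermediate
5 | 3-methoxy-4,6-bis(methoxymethoxy)-2-benzofuran-1(3H)-one (racemic) | O=C1OC(OC)c2c(OCOC)cc(OCOC)cc21 | intermediate
6 | 7-bromo-3-methoxy-4,6-bis(methoxymethoxy)-2-benzofuran-1(3H)-one (racemic) | O=C1OC(OC)c2c(OCOC)cc(OCOC)c(Br)c21 | intermediate
7 | 3-methoxy-4,6-bis(methoxymethoxy)-7-(3-methylbut-2-en-1-yl)-2-benzofuran-1(3H)-one (racemic) | O=C1OC(OC)c2c(OCOC)cc(OCOC)c(CC=C(C)C)c21 | intermediate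
8 | 2-chloro-3-methylphenol | Cc1cccc(O)c1Cl | starting material
9 | 2-chloro-1-(methoxymethoxy)-3-methylbenzene | COCOc1cccc(C)c1Cl | intermediate
10 | 2-[4-chloro-3-(methoxymethoxy)-5-methylphenyl]-4,4,5,5-tetramethyl-1,3,2-dioxaborolane | COCOc1cc(B2OC(C)(C)C(C)(C)O2)cc(C)c1Cl | intermediate
11 | 4-chloro-3-(methoxymethoxy)-5-methylphenol | COCOc1cc(O)cc(C)c1Cl | intermediate
12 | 2-chloro-5-methoxy-1-(methoxymethoxy)-3-methylbenzene | COCOc1cc(OC)cc(C)c1Cl | intermediate
13 | [3-chloro-6-methoxy-2-(methoxymethoxy)-4-methylphenyl]lithium | [Li]c1c(OC)cc(C)c(Cl)c1OCOC | intermediate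
14 | lithium 1-[3-chloro-6-methoxy-2-(methoxymethoxy)-4-methylphenyl]-3-methoxy-4,6-bis(methoxymethoxy)-7-(3-methylbut-2-en-1-yl)-1,3-dihydro-2-benzofuran-1-olate (mixture of diastereomers) | [Li]OC1(c2c(OC)cc(C)c(Cl)c2OCOC)OC(OC)c2c(OCOC)cc(OCOC)c(CC=C(C)C)c21 | intermediate
15 | 2-[3-chloro-6-methoxy-2-(methoxymethoxy)-4-methylbenzoyl]-4,6-bis(methoxymethoxy)-3-(3-methylbut-2-en-1-yl)benzaldehyde | COCOc1c(Cl)c(C)cc(OC)c1C(=O)c1c(C=O)c(OCOC)cc(OCOC)c1CC=C(C)C | intermediate
16 | Pestalone F, 2-(3-chloro-2-hydroxy-6-methoxy-4-methylbenzoyl)-4,6-dihydroxy-3-(3-methylbut-2-en-1-yl)benzaldehyde | COc1cc(C)c(Cl)c(O)c1C(=O)c1c(C=O)c(O)cc(O)c1CC=C(C)C | target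

**Count and risks**

Total steps: 11. Longest linear sequence: 8 steps (steps 1–6, 10, 11); the ring-A branch is steps 7–9.

Steps most likely to fail:

Step 10. What may go wrong is proton transfer from the acetal C3–H of 7 to the aryllithium instead of carbonyl addition, or early collapse of the lactolate so that a second aryllithium adds to the freed aldehyde. The fallback uses known chemistry, sets out from 7 and returns at 15. Compound 7 is reduced with NaBH4 in aqueous NaOH–THF (the pseudo-ester opens to the formyl carboxylate, which is reduced) and acidified to pH 3, so that the hydroxy acid lactonises to the phthalide 4,6-bis(methoxymethoxy)-7-(3-methylbut-2-en-1-yl)-2-benzofuran-1(3H)-one F1, which has no leaving group at C3. Aryllithium 13 is added to F1 at −78 °C to give the lactol 1-[3-chloro-6-methoxy-2-(methoxymethoxy)-4-methylphenyl]-4,6-bis(methoxymethoxy)-7-(3-methylbut-2-en-1-yl)-1,3-dihydro-2-benzofuran-1-ol F2 (ring tautomer of the 2-(hydroxymethyl)benzophenone). Oxidation of its open form with activated MnO2 in CH2Cl2 should then give 15.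

Step 11. What may go wrong is acid-promoted addition of the freed 6-OH to the prenyl double bond, or acid-promoted hydride shift and lactonisation of the formyl ketone. The fallback sets out from 15 and returns at 16 without Brønsted acid. Acetal-to-silyl-ether exchange with TMSOTf and 2,2′-bipyridyl in CH2Cl2 at 0 °C should convert the three aryl MOM ethers into the tris(trimethylsilyl) ether 2-{3-chloro-6-methoxy-4-methyl-2-[(trimethylsilyl)oxy]benzoyl}-3-(3-methylbut-2-en-1-yl)-4,6-bis[(trimethylsilyl)oxy]benzaldehyde F3. The aryl silyl ethers are then cleaved at neutral pH with water–THF to give 16.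

Step 6. What may go wrong is allylic transposition during transmetalation or reductive elimination (branched 1,1-dimethylallyl coupling), or slow oxidative addition at the doubly ortho-substituted bromide with protodebromination. The fallback sets out from 6 and returns at 7. Stille coupling of 6 with allyltributylstannane, which has no regiochemical issue, should give 3-methoxy-4,6-bis(methoxymethoxy)-7-(prop-2-en-1-yl)-2-benzofuran-1(3H)-one F4. Olefin cross-metathesis of F4 with 2-methylbut-2-ene (second-generation ruthenium benzylidene catalyst, CH2Cl2, 40 °C) then converts allyl into prenyl to give 7.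

Further compounds
F1 | step 10 | 4,6-bis(methoxymethoxy)-7-(3-methylbut-2-en-1-yl)-2-benzofuran-1(3H)-one | O=C1OCc2c(OCOC)cc(OCOC)c(CC=C(C)C)c21
F2 | step 10 | 1-[3-chloro-6-methoxy-2-(methoxymethoxy)-4-methylphenyl]-4,6-bis(methoxymethoxy)-7-(3-methylbut-2-en-1-yl)-1,3-dihydro-2-benzofuran-1-ol | OC1(c2c(OC)cc(C)c(Cl)c2OCOC)OCc2c(OCOC)cc(OCOC)c(CC=C(C)C)c21
F3 | step 11 | 2-{3-chloro-6-methoxy-4-methyl-2-[(trimethylsilyl)oxy]benzoyl}-3-(3-methylbut-2-en-1-yl)-4,6-bis[(trimethylsilyl)oxy]benzaldehyde | C[Si](C)(C)Oc1c(Cl)c(C)cc(OC)c1C(=O)c1c(C=O)c(O[Si](C)(C)C)cc(O[Si](C)(C)C)c1CC=C(C)C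
F4 | step 6 | 3-methoxy-4,6-bis(methoxymethoxy)-7-(prop-2-en-1-yl)-2-benzofuran-1(3H)-one | O=C1OC(OC)c2c(OCOC)cc(OCOC)c(CC=C)c21
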